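The target, a trans-2-aryl-2,3-dihydrobenzofuran, is disconnected at the O1–C2 bond of its dihydrofuran ring. C2 carries both O1 and the 4-hydroxyphenyl ring C, so it can be flattened to a para-quinone methide, and C3 is an acidic α-aryl ester carbon next to ring A; the key step uses both facts. A chiral phosphoric acid should turn a stereorandom aldol adduct, a 2-(2-hydroxyaryl)-3-hydroxy-3-(4-hydroxyphenyl)propanoate, into the quinone methide, and the ring-A phenol should close the ring, so that four stereoisomers give one (2R,3R) ester in one operation. The two agmatine amides follow by a Heck reaction and a double amidation.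

Key step: step 5

Remark: the silylated aldehyde and the di-Boc-agmatine are taken as purchasable; the sense of induction of the phosphoric acid cannot be predicted, so the antipode that delivers the (2R,3R) ester is to be fixed by a screen; the last two compounds are handled as bis(trifluoroacetate) salts and drawn as free bases.

Step 1
Reactants: 1 2-(5-bromo-2-hydroxyphenyl)acetic acid
Product: 2 tert-butyl 2-(5-bromo-2-hydroxyphenyl)acetate
Conditions: Cl3CC(=NH)Ot-Bu (2 equiv), CH2Cl2–cyclohexane, rt
Reagents that add atoms: tert-butyl 2,2,2-trichloroacetimidate, CC(C)(C)OC(=N)C(Cl)(Cl)Cl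
Why: Esterification by tert-butyl transfer from a trichloroacetimidate, which only the carboxylic acid is acidic enough to protonate, so the phenol stays free and no strong acid is present that could close the hydroxy acid to the benzofuranone.

Step 2
Reactants: 2 tert-butyl 2-(5-bromo-2-hydroxyphenyl)acetate
Product: 3 tert-butyl 2-[5-bromo-2-(tert-butyldimethylsilyloxy)phenyl]acetate
Conditions: TBSCl, imidazole, DMF, rt
Reagents that add atoms: tert-butyldimethylsilyl chloride, CC(C)(C)[Si](C)(C)Cl
Why: Standard silylation of a phenol, which masks the acidic ring-A hydroxyl before the enolate is formed.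

Step 3
Reactants: 3 tert-butyl 2-[5-bromo-2-(tert-butyldimethylsilyloxy)phenyl]acetate; 4 4-(tert-butyldimethylsilyloxy)benzaldehyde
Product: 6 tert-butyl 2-[5-bromo-2-(tert-butyldimethylsilyloxy)phenyl]-3-hydroxy-3-[4-(tert-butyldimethylsilyloxy)phenyl]propanoate (all four stereoisomers), via lithium enolate 5 (not isolated)
Conditions: LiN(i-Pr)2, THF, −78 °C; then 4, −78 °C; AcOH quench at −78 °C
Reagents that add atoms: none
Why: Aldol addition of the lithium enolate of an arylacetate to a non-enolisable aldehyde; the amide base does not exchange the aryl bromide, the cold quench prevents retro-aldol, and no stereocontrol is sought because both new centres are erased or equilibrated in step 5.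

Step 4
Reactants: 6 the bis-silylated aldol adduct
Product: 7 tert-butyl 2-(5-bromo-2-hydroxyphenyl)-3-hydroxy-3-(4-hydroxyphenyl)propanoate (all four stereoisomers)
Conditions: Bu4NF (2.2 equiv), AcOH (2.4 equiv), THF, 0 °C
Reagents that add atoms: none
Why: Fluoride cleavage of the two aryl silyl ethers, buffered with acetic acid so that no free alkoxide or phenoxide can trigger retro-aldol, dehydration or attack on the tert-butyl ester, which itself is too hindered to lactonise with the ortho phenol.

Step 5
Reactants: 7 tert-butyl 2-(5-bromo-2-hydroxyphenyl)-3-hydroxy-3-(4-hydroxyphenyl)propanoate (all four stereoisomers)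
Product: 10 tert-butyl (2R,3R)-5-bromo-2-(4-hydroxyphenyl)-2,3-dihydro-1-benzofuran-3-carboxylate, via para-quinone methide 8 (not isolated), via hydroxystilbene tautomer 9 (not isolated)
Conditions: the appropriate enantiomer of 3,3'-bis(2,4,6-triisopropylphenyl)-1,1'-binaphthyl-2,2'-diyl hydrogen phosphate (10 mol %), 5 Å MS, CH2Cl2–toluene (1:1), 0.01 M, −20 to 0 °C; cold filtration through NaHCO3/silica
Reagents that add atoms: none
Why: Proposed new method: the acid protonates the benzylic hydroxyl of 7, water leaves with push from the para hydroxyl of ring C, and the planar quinone methide 8 that results has lost the C2 configuration of every isomer, while its C3 hydrogen, flanked by the ester, ring A and the quinone methide, is shuttled by the phosphate through hydroxystilbene 9 so that the C3 epimers interconvert. The ring-A hydroxyl then adds to the exocyclic carbon of 8 in a 5-exo-trig oxa-1,6-addition that forms O1–C2, closes the dihydrofuran ring and restores the aromatic ring C. The closest known reaction type is the chiral phosphoric acid-catalysed enantioselective 1,6-addition of nucleophiles to para-quinone methides generated in situ from 4-hydroxybenzylic alcohols; an intramolecular phenol nucleophile combined with a labile neighbouring centre has not been shown. C2 should be set by the catalyst, which holds the quinone methide oxygen through P–OH and the attacking phenol through P=O and so offers one face of the exocyclic carbon, and C3 by dynamic kinetic resolution, because only the epimer that closes with the bulky tert-butyl ester trans to ring C fits the pocket and the other returns through 9. The step needs kinetic control over face and epimer without re-ionisation of 10, and the substrate helps through the ortho placement of the nucleophile (fast closure at low temperature and high dilution), the tert-butyl ester (strong trans bias, no lactonisation) and the sieves that remove water; the phenol of 10 is capped at once in step 6.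

Step 6
Reactants: 10 tert-butyl (2R,3R)-5-bromo-2-(4-hydroxyphenyl)-2,3-dihydro-1-benzofuran-3-carboxylate
Product: 11 tert-butyl (2R,3R)-2-(4-acetoxyphenyl)-5-bromo-2,3-dihydro-1-benzofuran-3-carboxylate
Conditions: Ac2O, pyridine, CH2Cl2, 0 °C (on the crude product of step 5)
Reagents that add atoms: acetic anhydride, CC(=O)OC(C)=O
Why: Acylation of the phenol (esterification) removes the para-hydroxyl push, so C2 can no longer ionise and the configuration is locked for the rest of the route.

Step 7
Reactants: 11 tert-butyl (2R,3R)-2-(4-acetoxyphenyl)-5-bromo-2,3-dihydro-1-benzofuran-3-carboxylate; 12 tert-butyl acrylate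
Product: 13 tert-butyl (2R,3R)-2-(4-acetoxyphenyl)-5-[(E)-3-tert-butoxy-3-oxoprop-1-enyl]-2,3-dihydro-1-benzofuran-3-carboxylate
Conditions: Pd2(dba)3 (2.5 mol %), [HP(t-Bu)3]BF4 (10 mol %), Cy2NMe (1.5 equiv), 1,4-dioxane, rt to 45 °C
Reagents that add atoms: none
Why: Mizoroki–Heck reaction of the aryl bromide gives the (E)-cinnamate by syn insertion and syn β-hydride elimination; the hindered amine and low temperature spare the acidic C3–H, and any C3 epimerisation would return to the favoured trans isomer because C2 is fixed.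

Step 8
Reactants: 13 the di-tert-butyl ester
Product: 14 (2R,3R)-2-(4-acetoxyphenyl)-5-[(E)-2-carboxyethenyl]-2,3-dihydro-1-benzofuran-3-carboxylic acid
Conditions: CF3CO2H–CH2Cl2 (1:2), 0 °C to rt
Reagents that add atoms: none
Why: Acidolysis of both tert-butyl esters with loss of isobutene; the aryl acetate and the now non-ionisable benzylic ether are stable to this acid.

Step 9
Reactants: 14 the diacid; 15 N,N'-di-Boc-agmatine (2.1 equiv)
Product: 17 (2R,3R)-2-(4-acetoxyphenyl)-N-[4-(N',N''-di-Boc-guanidino)butyl]-5-[(E)-3-{[4-(N',N''-di-Boc-guanidino)butyl]amino}-3-oxoprop-1-enyl]-2,3-dihydro-1-benzofuran-3-carboxamide, via bis(azabenzotriazolyl) ester 16 (not isolated)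
Conditions: EDC·HCl (2.4 equiv), 1-hydroxy-7-azabenzotriazole (2.4 equiv), N-methylmorpholine, DMF, 0 °C to rt
Reagents that add atoms: none
Why: Carbodiimide/hydroxyazabenzotriazole amide coupling of both carboxyl groups through active ester 16; the weak base and low temperature limit deprotonation at C3, and trans remains the thermodynamic arrangement while C2 is locked.

Step 10
Reactants: 17 the tetra-Boc bis-amide
Product: 18 (2R,3R)-2-(4-acetoxyphenyl)-N-(4-guanidinobutyl)-5-{(E)-3-[(4-guanidinobutyl)amino]-3-oxoprop-1-enyl}-2,3-dihydro-1-benzofuran-3-carboxamide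
Conditions: CF3CO2H–CH2Cl2 (1:1), 0 °C to rt
Reagents that add atoms: none
Why: Acidolysis of the four Boc carbamates; with the phenol still acetylated the C2–O1 bond cannot ionise in the strong acid.

Step 11
Reactants: 18 the O-acetyl bis-guanidine
Product: 19 (2R,3R)-N-(4-guanidinobutyl)-5-{(E)-3-[(4-guanidinobutyl)amino]-3-oxoprop-1-enyl}-2-(4-hydroxyphenyl)-2,3-dihydro-1-benzofuran-3-carboxamide
Conditions: NH3 (7 M in MeOH), 0 °C to rt; reversed-phase HPLC (H2O–MeCN, 0.1 % CF3CO2H)
Reagents that add atoms: none
Why: Ammonolysis of the aryl acetate under nearly neutral conditions, in which the guanidinium groups stay protonated and neither C2 nor C3 is endangered.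

Compound list
1 | 2-(5-bromo-2-hydroxyphenyl)acetic acid | OC(=O)Cc1cc(Br)ccc1O | starting material
2 | tert-butyl 2-(5-bromo-2-hydroxyphenyl)acetate | CC(C)(C)OC(=O)Cc1cc(Br)ccc1O | intermediate
3 | tert-butyl 2-[5-bromo-2-(tert-butyldimethylsilyloxy)phenyl]acetate | CC(C)(C)OC(=O)Cc1cc(Br)ccc1O[Si](C)(C)C(C)(C)C | intermediate
4 | 4-(tert-butyldimethylsilyloxy)benzaldehyde | O=Cc1ccc(O[Si](C)(C)C(C)(C)C)cc1 | starting material
5 | lithium enolate of 3 | CC(C)(C)OC(O[Li])=Cc1cc(Br)ccc1O[Si](C)(C)C(C)(C)C | intermediate
6 | tert-butyl 2-[5-bromo-2-(tert-butyldimethylsilyloxy)phenyl]-3-hydroxy-3-[4-(tert-butyldimethylsilyloxy)phenyl]propanoate, four stereoisomers | CC(C)(C)OC(=O)C(c1cc(Br)ccc1O[Si](C)(C)C(C)(C)C)C(O)c1ccc(O[Si](C)(C)C(C)(C)C)cc1 | intermediate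
7 | tert-butyl 2-(5-bromo-2-hydroxyphenyl)-3-hydroxy-3-(4-hydroxyphenyl)propanoate, four stereoisomers | CC(C)(C)OC(=O)C(c1cc(Br)ccc1O)C(O)c1ccc(O)cc1 | intermediate
8 | tert-butyl 2-(5-bromo-2-hydroxyphenyl)-3-(4-oxocyclohexa-2,5-dien-1-ylidene)propanoate, racemic | CC(C)(C)OC(=O)C(c1cc(Br)ccc1O)C=C1C=CC(=O)C=C1 | intermediate
9 | tert-butyl 2-(5-bromo-2-hydroxyphenyl)-3-(4-hydroxyphenyl)prop-2-enoate, E/Z mixture | CC(C)(C)OC(=O)C(c1cc(Br)ccc1O)=Cc1ccc(O)cc1 | intermediate
10 | tert-butyl (2R,3R)-5-bromo-2-(4-hydroxyphenyl)-2,3-dihydro-1-benzofuran-3-carboxylate | Brc1ccc2c(c1)[C@@H](C(=O)OC(C)(C)C)[C@H](c1ccc(O)cc1)O2 | intermediate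
11 | tert-butyl (2R,3R)-2-(4-acetoxyphenyl)-5-bromo-2,3-dihydro-1-benzofuran-3-carboxylate | Brc1ccc2c(c1)[C@@H](C(=O)OC(C)(C)C)[C@H](c1ccc(OC(C)=O)cc1)O2 | intermediate
12 | tert-butyl acrylate | C=CC(=O)OC(C)(C)C | starting material
13 | tert-butyl (2R,3R)-2-(4-acetoxyphenyl)-5-[(E)-3-tert-butoxy-3-oxoprop-1-enyl]-2,3-dihydro-1-benzofuran-3-carboxylate | CC(C)(C)OC(=O)/C=C/c1ccc2c(c1)[C@@H](C(=O)OC(C)(C)C)[C@H](c1ccc(OC(C)=O)cc1)O2 | intermediate
14 | (2R,3R)-2-(4-acetoxyphenyl)-5-[(E)-2-carboxyethenyl]-2,3-dihydro-1-benzofuran-3-carboxylic acid | OC(=O)/C=C/c1ccc2c(c1)[C@@H](C(O)=O)[C@H](c1ccc(OC(C)=O)cc1)O2 | intermediate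
15 | N,N'-di-Boc-agmatine | NCCCCN=C(NC(=O)OC(C)(C)C)NC(=O)OC(C)(C)C | starting material
16 | bis(7-azabenzotriazol-1-yl) ester of 14 | O=C(On1nnc2cccnc12)/C=C/c1ccc2c(c1)[C@@H](C(=O)On1nnc3cccnc13)[C@H](c1ccc(OC(C)=O)cc1)O2 | intermediate
17 | (2R,3R)-2-(4-acetoxyphenyl)-N-[4-(N',N''-di-Boc-guanidino)butyl]-5-[(E)-3-{[4-(N',N''-di-Boc-guanidino)butyl]amino}-3-oxoprop-1-enyl]-2,3-dihydro-1-benzofuran-3-carboxamide | CC(C)(C)OC(=O)NC(NC(=O)OC(C)(C)C)=NCCCCNC(=O)/C=C/c1ccc2c(c1)[C@@H](C(=O)NCCCCN=C(NC(=O)OC(C)(C)C)NC(=O)OC(C)(C)C)[C@H](c1ccc(OC(C)=O)cc1)O2 | intermediate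
18 | (2R,3R)-2-(4-acetoxyphenyl)-N-(4-guanidinobutyl)-5-{(E)-3-[(4-guanidinobutyl)amino]-3-oxoprop-1-enyl}-2,3-dihydro-1-benzofuran-3-carboxamide (bis(trifluoroacetate) salt) | NC(N)=NCCCCNC(=O)/C=C/c1ccc2c(c1)[C@@H](C(=O)NCCCCN=C(N)N)[C@H](c1ccc(OC(C)=O)cc1)O2 | intermediate
19 | (2R,3R)-N-(4-guanidinobutyl)-5-{(E)-3-[(4-guanidinobutyl)amino]-3-oxoprop-1-enyl}-2-(4-hydroxyphenyl)-2,3-dihydro-1-benzofuran-3-carboxamide (bis(trifluoroacetate) salt) | NC(N)=NCCCCNC(=O)/C=C/c1ccc2c(c1)[C@@H](C(=O)NCCCCN=C(N)N)[C@H](c1ccc(O)cc1)O2 | target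

Total step count: 11. Longest linear sequence: 11 steps (1 to 19); 4, 12 and 15 enter as purchased building blocks.

Steps most likely to fail

Step 5. Stereoconvergence may be incomplete: ring closure can outrun the C3 equilibration, or the product can re-ionise at C2 under the catalyst, and either erodes enantiomeric purity. Ionisation of the ester-substituted carbinol may also be slow, or material may drain into the hydroxystilbene. The fallback sets out from 7 and gives up catalyst control. An achiral acid, (PhO)2P(O)OH (10 mol %) in CH2Cl2 at rt, is left to act under thermodynamic control, which is the known acid-mediated closure of phenolic diaryl carbinols to trans-phenylcoumarans through the quinone methide. This should give racemic tert-butyl trans-5-bromo-2-(4-hydroxyphenyl)-2,3-dihydro-1-benzofuran-3-carboxylate F1. Its enantiomers are then separated by preparative chromatography on a chiral stationary phase (supercritical CO2/MeOH, amylose carbamate column), and the (2R,3R) antipode re-enters the route as 10.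

Step 7. The electron-rich aryl bromide may need more heat than the C3 centre tolerates in the presence of amine, with loss of C3 configuration or β-elimination of the ring oxygen. The fallback sets out from 11 and avoids base altogether. A Stille coupling with Bu3SnCH=CH2 (Pd(PPh3)4, toluene, 90 °C) should give tert-butyl (2R,3R)-2-(4-acetoxyphenyl)-5-ethenyl-2,3-dihydro-1-benzofuran-3-carboxylate F2. Cross-metathesis of F2 with 12 (second-generation Grubbs catalyst, RuCl2(=CHPh)(PCy3)(H2IMes), CH2Cl2, 40 °C) should then deliver the (E)-cinnamate, and the route is rejoined at 13.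

Step 9. The hindered C3 carboxyl couples more slowly than the acrylic one, so driving the second coupling prolongs the exposure of the activated C3 acid to base (epimerisation, ring opening) and lets excess amine attack the aryl acetate. The fallback sets out from 11 and 15, forms the two amide bonds separately and brings in the side-arm amide through the Heck partner.
- CF3CO2H–CH2Cl2 on 11 should give (2R,3R)-2-(4-acetoxyphenyl)-5-bromo-2,3-dihydro-1-benzofuran-3-carboxylic acid F3.
- A single coupling of F3 with one equivalent of 15 (EDC·HCl, 1-hydroxy-7-azabenzotriazole, N-methylmorpholine, 0 °C) should give (2R,3R)-2-(4-acetoxyphenyl)-5-bromo-N-[4-(N',N''-di-Boc-guanidino)butyl]-2,3-dihydro-1-benzofuran-3-carboxamide F4.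
- Acylation of 15 with acryloyl chloride (Et3N, CH2Cl2, −20 °C) should give N-[4-(N',N''-di-Boc-guanidino)butyl]acrylamide F5.
- A Heck reaction of F4 with F5 under the conditions of step 7 joins the two, and the route is rejoined at 17; the C3 amide is also far less prone to deprotonation than the ester during this Heck reaction.

Further compounds
F1 | step 5 | racemic tert-butyl trans-5-bromo-2-(4-hydroxyphenyl)-2,3-dihydro-1-benzofuran-3-carboxylate | Brc1ccc2c(c1)[C@@H](C(=O)OC(C)(C)C)[C@H](c1ccc(O)cc1)O2.Brc1ccc2c(c1)[C@H](C(=O)OC(C)(C)C)[C@@H](c1ccc(O)cc1)O2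
F2 | step 7 | tert-butyl (2R,3R)-2-(4-acetoxyphenyl)-5-ethenyl-2,3-dihydro-1-benzofuran-3-carboxylate | C=Cc1ccc2c(c1)[C@@H](C(=O)OC(C)(C)C)[C@H](c1ccc(OC(C)=O)cc1)O2
F3 | step 9 | (2R,3R)-2-(4-acetoxyphenyl)-5-bromo-2,3-dihydro-1-benzofuran-3-carboxylic acid | Brc1ccc2c(c1)[C@@H](C(O)=O)[C@H](c1ccc(OC(C)=O)cc1)O2
F4 | step 9 | (2R,3R)-2-(4-acetoxyphenyl)-5-bromo-N-[4-(N',N''-di-Boc-guanidino)butyl]-2,3-dihydro-1-benzofuran-3-carboxamide | Brc1ccc2c(c1)[C@@H](C(=O)NCCCCN=C(NC(=O)OC(C)(C)C)NC(=O)OC(C)(C)C)[C@H](c1ccc(OC(C)=O)cc1)O2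
F5 | step 9 | N-[4-(N',N''-di-Boc-guanidino)butyl]acrylamide | C=CC(=O)NCCCCN=C(NC(=O)OC(C)(C)C)NC(=O)OC(C)(C)C
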